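## Structural features

The target is an achiral flavone: a 4H-chromen-4-one in which benzenoid ring A is fused to pyranone ring C through C4a and C8a, and ring B, a 3,5-dihydroxy-4-methoxyphenyl group, is bonded to C2. Every carbon of ring A is substituted: hydroxyls at C5 and C7 alternate with methoxy groups at C6 and C8, and C3 of ring C carries a further methoxy group. The molecule therefore holds four free phenols beside four methyl ethers and no stereocentre. The free phenols, above all the pyrogallol-type ring B and the electron-rich ring A, are easily oxidised and have to travel as ethers that can be removed without touching a methyl ether. The real difficulty is the hexasubstituted ring A: its alternating oxygen pattern, and the need to tell O7 apart from the methoxy groups on both neighbouring carbons, leave little room for stepwise substitution of a simple phenol. Once the O1–C2 bond of ring C is cut, ring A becomes a 2-acylphloroglucinol that is symmetric about the axis through C4a and C7, so the oxygens on C5 and C8a are equivalent. The carbons C4a, C5, C6, C7, C8 and C8a carry oxygen at C5, C7 and C8a, the pattern of a folded triketo ester. The key step uses this feature: it forms C4a–C8a by Claisen closure of such a chain, stored as a 4-alkoxy-2-pyranone whose ring oxygen and lactone carbonyl oxygen end up on C5 and C8a.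

## Logic of the disconnections

16 is traced to 15 by cutting the three benzyl C–O bonds. All phenols that must stay masked carry the same group, so one neutral reduction frees them and the four methyl ethers are never at risk. The forward step must leave the C2–C3 double bond of the chromenone intact.

15 is opened at O1–C2 to the diketone 13, through the hemiketal 14. This removes ring C and exposes the symmetric acylphloroglucinol, so the forward closure cannot give a regioisomer whichever ortho hydroxyl attacks. The forward step needs acid mild enough to spare the benzyl ethers.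

13 is cut at C4a–C8a to the pyranone 11, through the open-chain ester 12. This is the strategic cut: it replaces a hexasubstituted benzene by an acyclic chain whose oxygen pattern is already correct, and 11 and 13 are isomers (C40H38O11), so nothing is lost. The forward step must fold in the Claisen mode and not in an aldol mode. It must also leave the C7 ether unchanged; an alkoxide different from the ether group could exchange at this vinylogous ester carbon, so the magnesium alkoxide is chosen to carry the same benzyl group as the C7 ether.

11 is cut at C2–C3, between the aroyl carbon and the methoxy-bearing carbon, to 8 and 10. This separates ring B as a simple non-enolisable ester. The forward step requires a dianion of 8 that reacts at its terminal carbon and not at C4a.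

10 comes from 9 by cutting the two benzyl C–O bonds; the forward step is a double etherification of equivalent phenols.

8 is cut at C4–C4a, between the side-chain methylene and the ketone carbon, to 6 and the acyl donor 7. The forward step relies on the 6-methyl group being the only acidic position of 6, since C3 and C5 carry methoxy groups. An N-methoxy-N-methylamide is chosen as donor so that the ketone appears only at the quench.

6 comes from 5 by cutting the benzyl C–O bond at O4. The forward step must alkylate O4 and not the lactone carbonyl oxygen.

5 is opened at the lactone C–O bond to the dioxo ester 4, so the heterocycle becomes a linear chain with all five oxygens in place. The forward step is a lactonisation.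

4 is cut between the acetyl carbonyl and the methoxy-bearing C4 to 2 and 3. The forward step requires γ-selective acylation of a dianion. This way of building the pyranone was preferred to a ketone plus malonyl dichloride condensation because the connectivity fixes the regiochemistry.

2 is cut at C2–C3 into two molecules of 1, a self-condensation that cannot give cross products.

## Other disconnections considered

Alternative 1: The cut is C8–C8a, with rings B and C already present. Behind it lies C4a–C5, made by adding a ring C pyranone metalated at the future C4a to the unsymmetrical squaric ester 3-tert-butoxy-4-methoxycyclobut-3-ene-1,2-dione A1. The adduct is 4-{6-[3,5-bis(benzyloxy)-4-methoxyphenyl]-5-methoxy-4-oxo-4H-pyran-3-yl}-2-tert-butoxy-4-hydroxy-3-methoxycyclobut-2-en-1-one A2. On heating, A2 should open by a 4π electrocyclic process to a dienylketene, whose ketene carbon closes onto C8a in a 6π process. Tautomerisation then gives the hydroquinone 2-[3,5-bis(benzyloxy)-4-methoxyphenyl]-7-tert-butoxy-5,8-dihydroxy-3,6-dimethoxy-4H-chromen-4-one A3.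
- In favour: the position of every ring A substituent is written into the cyclobutenone, the key step is neutral and thermal, and the whole flavone nucleus is delivered at once.
- Against: the metalated 4-pyranone is a fragile nucleophile. It must also choose between two very similar carbonyl groups of A1, and only the one next to the methoxy-bearing carbon leads to the right pattern. A3 is an air-sensitive hydroquinone that still needs selective methylation of O8 beside O5, and the tert-butyl ether needs an acid step that the all-benzyl plan avoids.
- Structure: the alternative makes the same ring but does not use its symmetry.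
- Mechanism: a pericyclic cascade has no competing folding modes, and on this point it is better than the chosen plan. Its weak point, the regiochemistry of the squarate addition, has no counterpart in the chosen plan.
- Step economy: three steps are needed after the key step (methylation, ether acidolysis, hydrogenolysis) against two, and the halogenated ring C building block costs several steps, so the chosen plan is shorter.

Alternative 2: The cuts are O1–C8a and C4–C4a, made in one operation. Fluoride (CsF) would release the ring A aryne from 3-(benzyloxy)-5-fluoro-2,4-dimethoxy-6-(trimethylsilyl)phenyl trifluoromethanesulfonate A4. The carboxylate of (2Z)-3-[3,5-bis(benzyloxy)-4-methoxyphenyl]-2-methoxyprop-2-enoic acid A5 adds through oxygen at C8a. The aryl anion at C4a then attacks the ester carbonyl, and acyl transfer gives (Z)-1-[4-(benzyloxy)-6-fluoro-2-hydroxy-3,5-dimethoxyphenyl]-3-[3,5-bis(benzyloxy)-4-methoxyphenyl]-2-methoxyprop-2-en-1-one A6.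
- In favour: two skeletal bonds form in one mild step, and rings A and B are joined with the full three-carbon bridge. In bonds formed per step it is better than the chosen plan, which forms one.
- Against: A4 is itself a hexasubstituted benzene, so the central difficulty of ring A is moved into the precursor and not removed. The aryne is flanked by fluorine on one side and methoxy on the other, and both direct the nucleophile to the remote carbon, so the sense of addition is not secured. The fluorine of A6 must later be exchanged for oxygen on an electron-rich ring activated only by the ortho ketone. A6 also needs an oxidative closure of ring C.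
- Structure: a fluorine stands in for O5, which the chosen plan obtains directly from the pyranone ring oxygen.
- Mechanism: both plans rest on known reaction types. The chosen plan controls its selectivity through the acidity of C4a and chelation, the alternative through a balance of two inductive effects.
- Step economy: three steps follow the key step (fluorine exchange, oxidative cyclisation, hydrogenolysis), and the route to A4 is long, so the overall count is higher.

Alternative 3: The cut is O1–C8a, with hydrogen on C8a in the precursor 1-[2,4-bis(benzyloxy)-3,5-dimethoxyphenyl]-3-(3,5-diacetoxy-4-methoxyphenyl)-2-methoxypropane-1,3-dione A7. Constant-current electrolysis at a graphite anode would oxidise ring A to its radical cation. The enol oxygen adds at C8a, and loss of a second electron and a proton would give 5,7-bis(benzyloxy)-2-[3,5-diacetoxy-4-methoxyphenyl]-3,6,8-trimethoxy-4H-chromen-4-one A8.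
- In favour: no ortho hydroxyl is needed, no chemical oxidant is spent, and the acetates on ring B raise its oxidation potential so that ring A should react first. In reagent economy of the ring C closure it is better than the chosen plan.
- Against: the alternative closes ring C, the easy ring, and leaves ring A to be bought with a pentasubstituted, unsymmetrical arene that is not readily made. Benzyl ethers on a tetra-alkoxy radical cation are exposed to anodic debenzylation and over-oxidation to quinones. Anodic closure of a chromenone from a 1,3-diketone would need method development.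
- Structure: the symmetry of ring A is lost, because A7 has only one position that can close.
- Mechanism: an oxidative radical-cation pathway on the most electron-rich part of the molecule is harder to control than an enolate acylation.
- Step economy: two steps follow the key step (acetate removal, hydrogenolysis), equal to the chosen plan, but the preparation of A7 is expected to be longer.

Key step: step 8

Remark on the chemistry: 2, 4, 11, 12 and 13 are written as keto tautomers; their methoxy-bearing CH centres epimerise through the enols, so they are handled as racemic or diastereomeric mixtures and carry no stereochemical information. The N-methoxy-N-methylamides 3 and 7 are taken as purchasable reagents.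

## Steps

Step 1
Reactants: 1 methyl methoxyacetate (two molecules)
Product: 2 methyl 2,4-dimethoxy-3-oxobutanoate (racemic, labile centre)
Conditions: NaH (0.55 equiv), MeOH (cat.), PhMe, 0 → 60 °C; then aq. HCl
Reagents that add atoms: none
Why: Claisen self-condensation; the enolate of 1 acylates a second molecule of 1 and the equilibrium is drawn to the product by deprotonation of the β-keto ester. Only one enolisable ester is present, so a single product is expected.

Step 2
Reactants: 2 methyl 2,4-dimethoxy-3-oxobutanoate; 3 N-methoxy-N-methylacetamide
Product: 4 methyl 2,4-dimethoxy-3,5-dioxohexanoate (mixture of tautomers and diastereomers, both centres labile)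
Conditions: 2 (1.5 equiv), LiN(iPr)2 (3.1 equiv), THF, −78 → −20 °C; 3 (1.0 equiv), −78 → 0 °C; then aq. HCl
Reagents that add atoms: none
Why: γ-Acylation of a β-keto ester dianion; the second deprotonation occurs at the C4 methylene and this more basic carbon attacks the amide, whose chelated tetrahedral adduct lasts until the quench and blocks double addition. The keto ester is used in excess because the adduct can pass a proton to unreacted dianion.

Step 3
Reactants: 4 methyl 2,4-dimethoxy-3,5-dioxohexanoate
Product: 5 4-hydroxy-3,5-dimethoxy-6-methyl-2H-pyran-2-one
Conditions: DBU (1.1 equiv), PhMe, 80 °C; then aq. HCl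
Reagents that add atoms: none
Why: Base-mediated lactonisation of a 3,5-dioxo ester; the enol oxygen of the C5 ketone attacks the ester carbonyl in a 6-exo-trig closure, methanol is lost, and the conjugated 4-hydroxy-2-pyranone is the thermodynamic sink.

Step 4
Reactants: 5 4-hydroxy-3,5-dimethoxy-6-methyl-2H-pyran-2-one
Product: 6 4-(benzyloxy)-3,5-dimethoxy-6-methyl-2H-pyran-2-one
Conditions: BnBr (1.2 equiv), K2CO3 (1.5 equiv), acetone, reflux
Reagents that add atoms: benzyl bromide, BrCc1ccccc1
Why: Williamson O-alkylation of the vinylogous acid; C3 is blocked by its methoxy group, and alkylation on O4 keeps the 2-pyranone conjugation, the usual outcome for 4-hydroxy-2-pyranones with carbonate bases and reactive halides.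

Step 5
Reactants: 6 4-(benzyloxy)-3,5-dimethoxy-6-methyl-2H-pyran-2-one; 7 N,2-dimethoxy-N-methylacetamide
Product: 8 4-(benzyloxy)-3,5-dimethoxy-6-(3-methoxy-2-oxopropyl)-2H-pyran-2-one
Conditions: LiN(SiMe3)2 (2.2 equiv), THF, −78 °C; 7 (1.1 equiv), −78 → −20 °C; then aq. HCl
Reagents that add atoms: none
Why: Lateral (vinylogous) metalation of the 6-methyl group of a 4-alkoxy-2-pyranone, the only acidic site because C3 and C5 are substituted, followed by C-acylation with the N-methoxy-N-methylamide. The second equivalent of base takes up the more acidic proton of the adduct.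

Step 6
Reactants: 9 methyl 3,5-dihydroxy-4-methoxybenzoate
Product: 10 methyl 3,5-bis(benzyloxy)-4-methoxybenzoate
Conditions: BnBr (2.4 equiv), K2CO3 (3 equiv), DMF, 50 °C
Reagents that add atoms: benzyl bromide, BrCc1ccccc1
Why: Williamson etherification of two equivalent phenols; the methyl ester is inert to carbonate in DMF.

Step 7
Reactants: 8 4-(benzyloxy)-3,5-dimethoxy-6-(3-methoxy-2-oxopropyl)-2H-pyran-2-one; 10 methyl 3,5-bis(benzyloxy)-4-methoxybenzoate
Product: 11 4-(benzyloxy)-6-{4-[3,5-bis(benzyloxy)-4-methoxyphenyl]-3-methoxy-2,4-dioxobutyl}-3,5-dimethoxy-2H-pyran-2-one (racemic, labile centre)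
Conditions: LiN(iPr)2 (3.1 equiv), THF, −78 → −20 °C; 10 (1.1 equiv), −78 → 0 °C; then cold 1 M HCl
Reagents that add atoms: none
Why: Claisen-type acylation of a 1,3-dianion with an ester; the first equivalent of base removes a C4a proton, the second the methoxy-bearing α'-proton, and the more basic terminal carbanion attacks the non-enolisable ester 10. The third equivalent deprotonates the new 1,3-diketone so that it cannot quench the dianion; the new CH(OMe) centre is labile and forms racemic.

Step 8
Reactants: 11 4-(benzyloxy)-6-{4-[3,5-bis(benzyloxy)-4-methoxyphenyl]-3-methoxy-2,4-dioxobutyl}-3,5-dimethoxy-2H-pyran-2-one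
Product: 13 1-[4-(benzyloxy)-2,6-dihydroxy-3,5-dimethoxyphenyl]-3-[3,5-bis(benzyloxy)-4-methoxyphenyl]-2-methoxypropane-1,3-dione (racemic; labile centre), via ring-opened benzyl ester 12 (not isolated)
Conditions: Mg(OBn)2 (3 equiv, from Bu2Mg and BnOH), BnOH–THF, 65 °C; then cold 1 M HCl
Reagents that add atoms: none
Why: Benzyloxide adds to the lactone carbonyl C8a and opens the 2-pyranone to the benzyl ester 12, in which the former ring oxygen is the C5 ketone, O7 remains a benzyl enol ether, and the chain is held as a magnesium bis-chelate (the C5/C4 enolate through C4a and the C4/C2 diketonate through C3). The C4a enolate then attacks the ester carbon C8a, benzyloxide leaves, and the cyclohexadienone tautomerises to the phloroglucinol, driven by aromatisation and formation of the chelated magnesium phenoxide. The closest known reaction type is the magnesium alkoxide induced conversion of 6-(2-oxoalkyl)-4-alkoxy-2-pyranones into 2-acylphloroglucinol monoethers, the Claisen mode of polyketide folding. Ring A closes in a 6-exo-trig Claisen (Dieckmann-type) mode, open to the enolate in either its enolexo or its enolendo form. No stereocentre is formed; the C3 methine enolises rapidly and stays racemic until it becomes sp2 in step 9. The selectivity needed is C-acylation from C4a in preference to aldol closures from the methoxy-bearing carbons C8 and C6 onto the C4 and C2 carbonyls; C4a is the only unsubstituted, doubly activated methylene, whereas C6 and C8 are hindered and their target carbonyls are tied up as magnesium enolates. A benzyl alkoxide free of methoxide and hydroxide makes any addition–elimination at the vinylogous ester carbon C7 degenerate and excludes saponification to an acid that could not undergo the Claisen closure. The diketonate form of the C2–C4 unit also shields it from retro-Claisen cleavage.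

Step 9
Reactants: 13 1-[4-(benzyloxy)-2,6-dihydroxy-3,5-dimethoxyphenyl]-3-[3,5-bis(benzyloxy)-4-methoxyphenyl]-2-methoxypropane-1,3-dione
Product: 15 7-(benzyloxy)-2-[3,5-bis(benzyloxy)-4-methoxyphenyl]-5-hydroxy-3,6,8-trimethoxy-4H-chromen-4-one, via 2-hydroxyflavanone hemiketal 14 (not isolated)
Conditions: p-TsOH·H2O (10 mol%), PhMe, 80 °C
Reagents that add atoms: none
Why: Acid-catalysed cyclodehydration of a 1-(2-hydroxyaryl)-1,3-diketone, the ring-closing stage of a Baker–Venkataraman flavone synthesis; a phenol oxygen adds to the C2 carbonyl (6-exo-trig) to give hemiketal 14, which loses water to the conjugated chromenone. The two ortho hydroxyls are equivalent by the symmetry of ring A, so one flavone should result, and the labile C3 centre becomes sp2.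

Step 10
Reactants: 15 7-(benzyloxy)-2-[3,5-bis(benzyloxy)-4-methoxyphenyl]-5-hydroxy-3,6,8-trimethoxy-4H-chromen-4-one
Product: 16 5,7-dihydroxy-2-(3,5-dihydroxy-4-methoxyphenyl)-3,6,8-trimethoxy-4H-chromen-4-one (5,7,3',5'-tetrahydroxy-3,6,8,4'-tetramethoxyflavone)
Conditions: H2 (1 atm), 10% Pd/C, EtOAc–MeOH (1:1), rt
Reagents that add atoms: none
Why: Catalytic hydrogenolysis of three aryl benzyl ethers over palladium on carbon; methyl ethers and the tetrasubstituted C2–C3 double bond of the chromenone are not reduced under these mild conditions.

## Compound list

1 | methyl methoxyacetate | COCC(=O)OC | starting material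
2 | methyl 2,4-dimethoxy-3-oxobutanoate (racemic, labile centre) | COCC(=O)C(OC)C(=O)OC | intermediate
3 | N-methoxy-N-methylacetamide | CC(=O)N(C)OC | starting material
4 | methyl 2,4-dimethoxy-3,5-dioxohexanoate (mixture of diastereomers, labile centres) | CC(=O)C(OC)C(=O)C(OC)C(=O)OC | intermediate
5 | 4-hydroxy-3,5-dimethoxy-6-methyl-2H-pyran-2-one | COc1c(O)c(OC)c(C)oc1=O | intermediate
6 | 4-(benzyloxy)-3,5-dimethoxy-6-methyl-2H-pyran-2-one | COc1c(OCc2ccccc2)c(OC)c(C)oc1=O | intermediate
7 | N,2-dimethoxy-N-methylacetamide | COCC(=O)N(C)OC | starting material
8 | 4-(benzyloxy)-3,5-dimethoxy-6-(3-methoxy-2-oxopropyl)-2H-pyran-2-one | COCC(=O)Cc1oc(=O)c(OC)c(OCc2ccccc2)c1OC | intermediate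
9 | methyl 3,5-dihydroxy-4-methoxybenzoate | COC(=O)c1cc(O)c(OC)c(O)c1 | starting material
10 | methyl 3,5-bis(benzyloxy)-4-methoxybenzoate | COC(=O)c1cc(OCc2ccccc2)c(OC)c(OCc2ccccc2)c1 | intermediate
11 | 4-(benzyloxy)-6-{4-[3,5-bis(benzyloxy)-4-methoxyphenyl]-3-methoxy-2,4-dioxobutyl}-3,5-dimethoxy-2H-pyran-2-one (racemic, labile centre) | COc1c(OCc2ccccc2)c(OC)c(CC(=O)C(OC)C(=O)c2cc(OCc3ccccc3)c(OC)c(OCc3ccccc3)c2)oc1=O | intermediate
12 | benzyl (2Z)-3-(benzyloxy)-9-[3,5-bis(benzyloxy)-4-methoxyphenyl]-2,4,8-trimethoxy-5,7,9-trioxonon-2-enoate (magnesium chelate in the flask; labile centres at C4 and C8) | CO/C(C(=O)OCc1ccccc1)=C(\OCc1ccccc1)C(OC)C(=O)CC(=O)C(OC)C(=O)c1cc(OCc2ccccc2)c(OC)c(OCc2ccccc2)c1 | intermediate (not isolated)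
13 | 1-[4-(benzyloxy)-2,6-dihydroxy-3,5-dimethoxyphenyl]-3-[3,5-bis(benzyloxy)-4-methoxyphenyl]-2-methoxypropane-1,3-dione (racemic, labile centre) | COC(C(=O)c1c(O)c(OC)c(OCc2ccccc2)c(OC)c1O)C(=O)c1cc(OCc2ccccc2)c(OC)c(OCc2ccccc2)c1 | intermediate
14 | 7-(benzyloxy)-2-[3,5-bis(benzyloxy)-4-methoxyphenyl]-2,5-dihydroxy-3,6,8-trimethoxy-2,3-dihydro-4H-chromen-4-one (racemic mixture of diastereomers) | COC1C(=O)c2c(O)c(OC)c(OCc3ccccc3)c(OC)c2OC1(O)c1cc(OCc2ccccc2)c(OC)c(OCc2ccccc2)c1 | intermediate (not isolated)
15 | 7-(benzyloxy)-2-[3,5-bis(benzyloxy)-4-methoxyphenyl]-5-hydroxy-3,6,8-trimethoxy-4H-chromen-4-one | COc1c(OCc2ccccc2)cc(-c2oc3c(OC)c(OCc4ccccc4)c(OC)c(O)c3c(=O)c2OC)cc1OCc1ccccc1 | intermediate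
16 | 5,7-dihydroxy-2-(3,5-dihydroxy-4-methoxyphenyl)-3,6,8-trimethoxy-4H-chromen-4-one | COc1c(O)cc(-c2oc3c(OC)c(O)c(OC)c(O)c3c(=O)c2OC)cc1O | target

## Step count and least certain steps

Total step count: 10. Longest linear sequence: 9 steps (1, 2, 3, 4, 5, 7, 8, 9, 10); step 6 is a one-step side branch.

Step 8 (key step). Three processes may interfere:
- closure in an aldol mode (C8 onto the C4 carbonyl, or C6 onto the C2 aryl ketone) in place of the Claisen mode;
- slow opening of the lactone once the side chain is doubly deprotonated and the nucleophile is the bulkier benzyloxide;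
- alkoxide-induced retro-Claisen fragmentation of the 2-methoxy-1,3-diketone.

All three are tied to the presence of the distal aryl diketone during the fold. The fallback sets out from 8, whose side chain lacks that unit. 8 is folded under the same magnesium benzyloxide conditions to the acetophenone 1-[4-(benzyloxy)-2,6-dihydroxy-3,5-dimethoxyphenyl]-2-methoxyethan-1-one F1. The polyanion of F1 (LiN(SiMe3)2, THF, −78 °C → rt) is then condensed with ester 10 in a crossed Claisen condensation, the direct form of the Baker–Venkataraman diketone synthesis. This returns to the route at 13 and also bypasses step 7.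

Step 7. The second deprotonation may be incomplete, the acidic product may quench unreacted dianion by proton transfer, and the excess amide base may add to the ester; each would lower conversion or consume 10. The fallback sets out from 8 and 10 and replaces the acylation by aldol addition and oxidation. Ester 10 is reduced with LiAlH4 to [3,5-bis(benzyloxy)-4-methoxyphenyl]methanol F2 and oxidised with MnO2 to 3,5-bis(benzyloxy)-4-methoxybenzaldehyde F3. The dianion of 8 (LiN(iPr)2, 2.1 equiv, THF, −78 °C) is added to F3, which needs no third equivalent of base, to give 4-(benzyloxy)-6-{4-[3,5-bis(benzyloxy)-4-methoxyphenyl]-4-hydroxy-3-methoxy-2-oxobutyl}-3,5-dimethoxy-2H-pyran-2-one F4. Oxidation of the β-hydroxy ketone with Dess–Martin periodinane returns to the route at 11.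

Step 2. The dianion of 2 carries a methoxy group on both nucleophilic carbons and is hindered and strongly basic, so proton transfer to the amide or to the adduct may outrun C-acylation. The fallback sets out from 2 and uses a neutral, masked dianion. Silylation (Me3SiCl, Et3N) gives methyl 2,4-dimethoxy-3-[(trimethylsilyl)oxy]but-2-enoate F5. A second silylation (LiN(iPr)2, Me3SiCl, THF, −78 °C) gives 1,2,4-trimethoxy-1,3-bis[(trimethylsilyl)oxy]buta-1,3-diene F6. F6 is acylated at its terminal carbon with acetyl chloride (CH2Cl2, −78 → 20 °C) and returns to the route at 4 after aqueous work-up.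

Step 4. The anion of 5 is ambident, and alkylation on the lactone carbonyl oxygen would divert material to the isomeric 2-benzyloxy-4-pyranone. The fallback sets out from 5 and returns at 6 by a Mitsunobu etherification (BnOH, PPh3, diisopropyl azodicarboxylate, THF, 0 °C → rt). Here the pyranone acts as the acidic partner towards an alkoxyphosphonium electrophile under neutral conditions, a setting in which 4-hydroxy-2-pyranones are known to react at O4; no new compound is made.

## Further compounds

F1 | step 8 | 1-[4-(benzyloxy)-2,6-dihydroxy-3,5-dimethoxyphenyl]-2-methoxyethan-1-one | COCC(=O)c1c(O)c(OC)c(OCc2ccccc2)c(OC)c1O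
F2 | step 7 | [3,5-bis(benzyloxy)-4-methoxyphenyl]methanol | OCc1cc(OCc2ccccc2)c(OC)c(OCc2ccccc2)c1
F3 | step 7 | 3,5-bis(benzyloxy)-4-methoxybenzaldehyde | O=Cc1cc(OCc2ccccc2)c(OC)c(OCc2ccccc2)c1
F4 | step 7 | 4-(benzyloxy)-6-{4-[3,5-bis(benzyloxy)-4-methoxyphenyl]-4-hydroxy-3-methoxy-2-oxobutyl}-3,5-dimethoxy-2H-pyran-2-one (racemic mixture of diastereomers) | COc1c(OCc2ccccc2)c(OC)c(CC(=O)C(OC)C(O)c2cc(OCc3ccccc3)c(OC)c(OCc3ccccc3)c2)oc1=O
F5 | step 2 | methyl 2,4-dimethoxy-3-[(trimethylsilyl)oxy]but-2-enoate (mixture of geometric isomers) | COCC(O[Si](C)(C)C)=C(OC)C(=O)OC
F6 | step 2 | 1,2,4-trimethoxy-1,3-bis[(trimethylsilyl)oxy]buta-1,3-diene (mixture of geometric isomers) | COC=C(O[Si](C)(C)C)C(OC)=C(OC)O[Si](C)(C)C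
F0 | step 4 | none | none
A1 | alternative 1 | 3-tert-butoxy-4-methoxycyclobut-3-ene-1,2-dione | COC1=C(OC(C)(C)C)C(=O)C1=O
A2 | alternative 1 | 4-{6-[3,5-bis(benzyloxy)-4-methoxyphenyl]-5-methoxy-4-oxo-4H-pyran-3-yl}-2-tert-butoxy-4-hydroxy-3-methoxycyclobut-2-en-1-one (racemic) | COc1c(OCc2ccccc2)cc(-c2occ(C3(O)C(OC)=C(OC(C)(C)C)C3=O)c(=O)c2OC)cc1OCc1ccccc1
A3 | alternative 1 | 2-[3,5-bis(benzyloxy)-4-methoxyphenyl]-7-tert-butoxy-5,8-dihydroxy-3,6-dimethoxy-4H-chromen-4-one | COc1c(OCc2ccccc2)cc(-c2oc3c(O)c(OC(C)(C)C)c(OC)c(O)c3c(=O)c2OC)cc1OCc1ccccc1
A4 | alternative 2 | 3-(benzyloxy)-5-fluoro-2,4-dimethoxy-6-(trimethylsilyl)phenyl trifluoromethanesulfonate | COc1c(OS(=O)(=O)C(F)(F)F)c([Si](C)(C)C)c(F)c(OC)c1OCc1ccccc1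
A5 | alternative 2 | (2Z)-3-[3,5-bis(benzyloxy)-4-methoxyphenyl]-2-methoxyprop-2-enoic acid | CO/C(C(=O)O)=C\c1cc(OCc2ccccc2)c(OC)c(OCc2ccccc2)c1
A6 | alternative 2 | (Z)-1-[4-(benzyloxy)-6-fluoro-2-hydroxy-3,5-dimethoxyphenyl]-3-[3,5-bis(benzyloxy)-4-methoxyphenyl]-2-methoxyprop-2-en-1-one | CO/C(C(=O)c1c(O)c(OC)c(OCc2ccccc2)c(OC)c1F)=C\c1cc(OCc2ccccc2)c(OC)c(OCc2ccccc2)c1
A7 | alternative 3 | 1-[2,4-bis(benzyloxy)-3,5-dimethoxyphenyl]-3-(3,5-diacetoxy-4-methoxyphenyl)-2-methoxypropane-1,3-dione (racemic, labile centre) | COC(C(=O)c1cc(OC)c(OCc2ccccc2)c(OC)c1OCc1ccccc1)C(=O)c1cc(OC(C)=O)c(OC)c(OC(C)=O)c1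
A8 | alternative 3 | 5,7-bis(benzyloxy)-2-[3,5-diacetoxy-4-methoxyphenyl]-3,6,8-trimethoxy-4H-chromen-4-one | COc1c(OC(C)=O)cc(-c2oc3c(OC)c(OCc4ccccc4)c(OC)c(OCc4ccccc4)c3c(=O)c2OC)cc1OC(C)=O
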